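**Retrosynthetic overview**
1. Target 11 comes from the symmetric bis-prenyl (Z)-stilbenediol 9 by one enantioselective mono-epoxidation with in-flask 5-exo phenol cyclisation; this breaks the symmetry, sets the only stereocentre and forms the dihydrofuran ring, the only ring made in the route, last.
2. Diol 9 comes from bis(1,1-dimethylallyl) ether 7 by a double aromatic Claisen rearrangement.
3. Ether 7 comes from tris-alkyne 5 by one Lindlar hydrogenation that sets the Z-alkene and unmasks both allyl ethers.
4. Tris-alkyne 5 comes from 5-(phenylethynyl)resorcinol 3 and 3-chloro-3-methylbut-1-yne; 3 comes from 5-iodoresorcinol and phenylacetylene (both benzene rings are bought).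

Assumption: 5-iodobenzene-1,3-diol, 3-chloro-3-methylbut-1-yne and the D-fructose-derived ketone catalyst are catalogue chemicals; phenylacetylene is the bulk aromatic feedstock. The stereocentre of the target is (S) (priorities O1 > CMe2OH > C3 > H). All Z-stilbenes are handled in amber glassware.

**Step 1**
Reactants: 1 5-iodobenzene-1,3-diol; 2 ethynylbenzene (phenylacetylene)
Product: 3 5-(phenylethynyl)benzene-1,3-diol
Conditions: Pd(PPh3)2Cl2 (2 mol %), CuI (4 mol %), Et3N (3 equiv), THF, 25–45 °C, Ar
Reagents that add atoms: none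
Why: Sonogashira coupling (oxidative addition of the aryl iodide to zerovalent palladium formed in situ, transmetalation of the copper acetylide, reductive elimination) tolerates free phenols and creates no stereocentre.

**Step 2**
Reactants: 3 5-(phenylethynyl)benzene-1,3-diol; 4 3-chloro-3-methylbut-1-yne (2.6 equiv)
Product: 5 1,3-bis[(2-methylbut-3-yn-2-yl)oxy]-5-(phenylethynyl)benzene
Conditions: CuCl2·2H2O (1 mol %), DBU (3 equiv), MeCN, 0 °C to rt, N2
Reagents that add atoms: none
Why: Copper-catalysed propargylic O-alkylation of phenols with a tertiary propargylic chloride (Godfrey-type 1,1-dimethylpropargyl ether synthesis) etherifies both phenols, and the internal diarylalkyne is inert.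

**Step 3**
Reactants: 5 1,3-bis[(2-methylbut-3-yn-2-yl)oxy]-5-(phenylethynyl)benzene
Product: 7 1,3-bis[(2-methylbut-3-en-2-yl)oxy]-5-[(Z)-2-phenylethenyl]benzene, via bis(dimethylallyl ether) alkyne 6 (not isolated)
Conditions: H2 (1 atm, stopped at 3.0 equiv uptake), 5% Pd/CaCO3 poisoned with Pb(OAc)2, quinoline, EtOAc, rt
Reagents that add atoms: none
Why: Lindlar semi-hydrogenation delivers H2 syn on the poisoned palladium surface, so the two terminal alkynes give vinyl groups and the diarylalkyne gives the Z-alkene; alkynes out-compete alkenes for the surface, so reduction stops at the triene.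

**Step 4**
Reactants: 7 1,3-bis[(2-methylbut-3-en-2-yl)oxy]-5-[(Z)-2-phenylethenyl]benzene
Product: 9 4,6-bis(3-methylbut-2-en-1-yl)-5-[(Z)-2-phenylethenyl]benzene-1,3-diol, via mono-rearranged phenol 8 (not isolated)
Conditions: o-xylene, PhNEt2 (0.2 equiv), 130 °C, 3 h, Ar, dark; chromatography
Reagents that add atoms: none
Why: Double aromatic Claisen rearrangement (two [3,3]-sigmatropic shifts, each followed by re-aromatising enolisation) turns each 1,1-dimethylallyl ether into an ortho-prenyl phenol; the ring carbon para to the other oxygen is the electronically preferred terminus, as in resorcinol diallyl ether, and the isomer prenylated between the oxygens is separated.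

**Step 5 (key step)**
Reactants: 9 4,6-bis(3-methylbut-2-en-1-yl)-5-[(Z)-2-phenylethenyl]benzene-1,3-diol
Product: 11 (2S)-2-(2-hydroxypropan-2-yl)-5-(3-methylbut-2-en-1-yl)-4-[(Z)-2-phenylethenyl]-2,3-dihydro-1-benzofuran-6-ol, via (R)-monoepoxide 10 (not isolated)
Conditions: 1,2:4,5-di-O-isopropylidene-β-D-erythro-2,3-hexodiulo-2,6-pyranose (D-fructose-derived Shi ketone, 0.3 equiv), KHSO5 (0.8 equiv, as 2KHSO5·KHSO4·K2SO4), K2CO3, Bu4NHSO4 (cat.), MeCN–CH2(OMe)2/aq. Na2B4O7 buffer (pH 10.5), −10 to 0 °C; then K2CO3, MeOH, rt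
Reagents that add atoms: potassium peroxymonosulfate KHSO5, [K+].[O-]S(=O)(=O)OO
Why: Proposed new method: the chiral dioxirane formed from the ketone and KHSO5 transfers oxygen through a spiro transition state to one of the two equivalent (homotopic) prenyl groups of 9, on the face that gives the (R)-epoxide as for other 2-methylalk-2-enes, and this first oxidation breaks the symmetry; the neighbouring phenoxide then opens the epoxide 5-exo-tet at the secondary carbon with inversion to give the (S)-dihydrobenzofuran. The closest known reaction is the Shi asymmetric epoxidation of O-protected ortho-prenylphenols followed by base-induced cyclisation. New here are the free phenols and the stop at mono-oxidation, which is enforced by sub-stoichiometric oxidant, so the yield is statistical (at most about 50% per pass) and recovered 9 is recycled. The hindered cis-stilbene alkene is a much poorer dioxirane substrate than the trisubstituted prenyl alkene.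

**Compound list**
1 | 5-iodobenzene-1,3-diol | Oc1cc(O)cc(I)c1 | starting material
2 | ethynylbenzene (phenylacetylene) | C#Cc1ccccc1 | starting material
3 | 5-(phenylethynyl)benzene-1,3-diol | Oc1cc(O)cc(C#Cc2ccccc2)c1 | intermediate
4 | 3-chloro-3-methylbut-1-yne | CC(C)(Cl)C#C | starting material
5 | 1,3-bis[(2-methylbut-3-yn-2-yl)oxy]-5-(phenylethynyl)benzene | C#CC(C)(C)Oc1cc(OC(C)(C)C#C)cc(C#Cc2ccccc2)c1 | intermediate
6 | 1,3-bis[(2-methylbut-3-en-2-yl)oxy]-5-(phenylethynyl)benzene | C=CC(C)(C)Oc1cc(OC(C)(C)C=C)cc(C#Cc2ccccc2)c1 | intermediate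
7 | 1,3-bis[(2-methylbut-3-en-2-yl)oxy]-5-[(Z)-2-phenylethenyl]benzene | C=CC(C)(C)Oc1cc(OC(C)(C)C=C)cc(/C=C\c2ccccc2)c1 | intermediate
8 | 2-(3-methylbut-2-en-1-yl)-5-[(2-methylbut-3-en-2-yl)oxy]-3-[(Z)-2-phenylethenyl]phenol | CC(C)=CCc1c(O)cc(OC(C)(C)C=C)cc1/C=C\c1ccccc1 | intermediate
9 | 4,6-bis(3-methylbut-2-en-1-yl)-5-[(Z)-2-phenylethenyl]benzene-1,3-diol | CC(C)=CCc1c(O)cc(O)c(CC=C(C)C)c1/C=C\c1ccccc1 | intermediate
10 | 4-{[(2R)-3,3-dimethyloxiran-2-yl]methyl}-6-(3-methylbut-2-en-1-yl)-5-[(Z)-2-phenylethenyl]benzene-1,3-diol | CC(C)=CCc1c(O)cc(O)c(C[C@H]2OC2(C)C)c1/C=C\c1ccccc1 | intermediate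
11 | (2S)-2-(2-hydroxypropan-2-yl)-5-(3-methylbut-2-en-1-yl)-4-[(Z)-2-phenylethenyl]-2,3-dihydro-1-benzofuran-6-ol | CC(C)=CCc1c(O)cc2c(c1/C=C\c1ccccc1)C[C@@H](C(C)(C)O)O2 | target

**Step count and risks**
Total step count: 5. Longest linear sequence: 5 steps (1/2 → 3 → 5 → 7 → 9 → 11).

The three steps most likely to fail:

Step 5. The free, electron-rich resorcinol ring may be oxidised by the dioxirane, and mono- versus bis-epoxidation is only statistical. The fallback sets out from 9 and masks the phenols: TBSCl and imidazole in DMF give 1,5-bis[(tert-butyldimethylsilyl)oxy]-2,4-bis(3-methylbut-2-en-1-yl)-3-[(Z)-2-phenylethenyl]benzene F1. The same ketone/KHSO5 epoxidation, now on a substrate of the well-precedented protected type, gives (2R)-2-{[2,4-bis[(tert-butyldimethylsilyl)oxy]-5-(3-methylbut-2-en-1-yl)-6-[(Z)-2-phenylethenyl]phenyl]methyl}-3,3-dimethyloxirane F2. Bu4NF in THF then removes both silyl groups and comes back to the route at 10, whose phenoxide closes to 11 as in the main step.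

Step 4. The first or second prenyl may migrate to the carbon between the two oxygens, which lowers the share of symmetric 9. The fallback sets out from 3 and moves the rearrangement to the alkyne stage, where the substituent flanking the desired positions is a slim, inductively withdrawing alkynyl group. tert-Butyl (2-methylbut-3-en-2-yl) carbonate F3 (from 2-methylbut-3-en-2-ol, n-BuLi and di-tert-butyl dicarbonate) and Pd(PPh3)4 (zerovalent palladium) in THF at 0 °C O-alkylate both phenols of 3 at the tertiary allyl terminus to give 6 as an isolated compound. Heating 6 in o-xylene at 130 °C gives, by way of 2-(3-methylbut-2-en-1-yl)-5-[(2-methylbut-3-en-2-yl)oxy]-3-(phenylethynyl)phenol F4, the diol 4,6-bis(3-methylbut-2-en-1-yl)-5-(phenylethynyl)benzene-1,3-diol F5. Lindlar semi-hydrogenation of its single alkyne (Pd/CaCO3 poisoned with Pb(OAc)2, quinoline, H2) comes back to the route at 9.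

Step 3. The terminal vinyl groups may be over-reduced before the slower diarylalkyne is consumed. The fallback sets out from 3 and splits the reduction in two. Lindlar semi-hydrogenation of 3 alone gives 5-[(Z)-2-phenylethenyl]benzene-1,3-diol F6. Copper-catalysed alkylation with 4 (CuCl2·2H2O, DBU, MeCN) gives 1,3-bis[(2-methylbut-3-yn-2-yl)oxy]-5-[(Z)-2-phenylethenyl]benzene F7. A second, fast Lindlar reduction of only the two terminal alkynes comes back to the route at 7.

**Further compounds**
F1 | step 5 | 1,5-bis[(tert-butyldimethylsilyl)oxy]-2,4-bis(3-methylbut-2-en-1-yl)-3-[(Z)-2-phenylethenyl]benzene | CC(C)=CCc1c(O[Si](C)(C)C(C)(C)C)cc(O[Si](C)(C)C(C)(C)C)c(CC=C(C)C)c1/C=C\c1ccccc1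
F2 | step 5 | (2R)-2-{[2,4-bis[(tert-butyldimethylsilyl)oxy]-5-(3-methylbut-2-en-1-yl)-6-[(Z)-2-phenylethenyl]phenyl]methyl}-3,3-dimethyloxirane | CC(C)=CCc1c(O[Si](C)(C)C(C)(C)C)cc(O[Si](C)(C)C(C)(C)C)c(C[C@H]2OC2(C)C)c1/C=C\c1ccccc1
F3 | step 4 | tert-butyl (2-methylbut-3-en-2-yl) carbonate | C=CC(C)(C)OC(=O)OC(C)(C)C
F4 | step 4 | 2-(3-methylbut-2-en-1-yl)-5-[(2-methylbut-3-en-2-yl)oxy]-3-(phenylethynyl)phenol | CC(C)=CCc1c(O)cc(OC(C)(C)C=C)cc1C#Cc1ccccc1
F5 | step 4 | 4,6-bis(3-methylbut-2-en-1-yl)-5-(phenylethynyl)benzene-1,3-diol | CC(C)=CCc1c(O)cc(O)c(CC=C(C)C)c1C#Cc1ccccc1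
F6 | step 3 | 5-[(Z)-2-phenylethenyl]benzene-1,3-diol | Oc1cc(O)cc(/C=C\c2ccccc2)c1
F7 | step 3 | 1,3-bis[(2-methylbut-3-yn-2-yl)oxy]-5-[(Z)-2-phenylethenyl]benzene | C#CC(C)(C)Oc1cc(OC(C)(C)C#C)cc(/C=C\c2ccccc2)c1
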